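In this closed, stirred vessel the solid substrate starts undissolved and target appears slowly, so I begin with what the earlier winter run can tell about the flask.

| flask | solid substrate | remark | time |
|---|---|---|---|
| winter | 0.015 M | run made earlier |  |
| flask | 0.010 M |  | 10 h |

winter run (percent of the solid substrate charged)

| time / min | target / % |
|---|---|
| 6.00 | 0 |
| 20.0 | 0 |
| 30.0 | 3 |
| 50.0 | 5 |
| 80.0 | 9 |
| 90.0 | 9 |
| 120 | 11 |

(readings scatter by 1.5 percentage points)

- as a solid, counted per litre of solution: solid substrate
- the numbers in the tables scatter by 1.5 percentage points (one standard deviation)
- at the start none of the solid substrate is in solution
- a reading or a percentage of target counts all its forms, free or not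

- time, not beyond 10 h, at which the flask holds most target
- the amount of target, in percent of the solid substrate charged, at that time
- the first time at which target reaches 23 %, in the same percent

Which numbers must be good? The ratio of charges, 1.50, matters most, because the time to 23 % moves by that factor according to whether target forms at the same amount per litre in both flasks or in proportion to the charge. The last winter reading comes next, since the time varies inversely with it, a higher reading giving an earlier time, and it carries 1.5 percentage points on 11 %, while the reading at 6.00 min stays out of the reckoning. I take the same amount per litre, a zero-order rate in the usual term, and carry the pace, 0.0825 /h, the fraction of the flask's charge made into target per hour. So the flask reaches 23 % at 2.79 h. Put back in, that amount is 15.3 % of the winter charge, a little above the last winter reading, so the line stretches only a little and I keep that time. The readings show no peak, so I give no number for the best.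

The forecast says 3.1 h (2.5 h to 4.5 h), later than my time, and puts the best at 70 % (42 % to 92 %) at 10 h (6 h to 10 h), on the ground that “Nothing shows target decay”.

The flask reaches the level at 2.53 h, earlier than my time, and holds its best, 32.4 %, at 3.79 h.

    starting material ⇌ target (K = 1.30, k = 0.0270 /min)
    starting material ⇌ isomer of the product (K = 3.00, k = 0.00310 /min)
    target ⇌ isomer of the product (k = 0.0250 /min)
    starting material + target ⇌ idle adduct, settled at all times (K = 2100 /M)
    solid substrate ⇌ starting material, rate k5*(cs5 - [starting material]) while solid is left; crystals form when [starting material] > cs5 (solubility = 8.70 mM, k = 0.00620 /min)
    target → over-reaction product (k = 0.0160 /min)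

Starting material and free target relax with a half-life of 0.242 h by that step alone, shorter than the 10 h allowed, and at the best time the flask's solid substrate stands at 0 %. From there target in the flask falls to 12.1 % at 10.0 h, while over-reaction product rises to 60.6 %. In the neighbour with 0.040 M of solid substrate, a quarter of the pace over 10 h gives 20.6 %; the computed amount is 18.0 %, with 34.4 % still solid.

The numbers in the tables are simulated for substances that don't exist, and the scatter is random.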